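Retrosynthesis cuts O23–C1 (macrolactone), C5–C6 (Suzuki–Miyaura), C20=C21 (Julia–Kocienski) and the C18=C19 and C6=C7 alkenes (olefination of C18 and C7 aldehydes), leaving a cis-decalin with C7/C18 carbinols, a C21–C27 sulfone and a C1–C5 iododienoate.
Enabling feature: ring A (C9–C14) carries oxygen at C11 and C13, and the ring B alkene C15=C16 starts one bond beyond fusion carbon C14. A C11 carbonyl with a β-oxygen at C13 and a δ,ε-alkene is what a [3,3] shift of an alkoxide bearing an alkoxyvinyl group leaves behind.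
C13–C14 is therefore cut (retro-oxy-Cope) to an endo-(E)-alkoxyvinyl bicyclo[2.2.2]octenol in which C11–C16 is a cage bond; the cage comes from a Diels–Alder reaction of guaiacol-derived 6,6-dimethoxycyclohexadienone with di-(−)-menthyl fumarate.
Forward order: cage (ring B is already in it) → ring A by oxy-Cope → C18 arm → union with the sulfone → C7 arm → 16-membered lactone → carbamate and unmasking.
Stereochemistry: C9, C16 and C17 come from the cycloaddition (menthyl esters as chiral handle), C8 from face-selective enolate methylation on the cage, C13/C14 from the boat-shaped rearrangement, C11 from axial hydride delivery. C26 comes from D-alaninal and C22–C25 from two (E)-crotylborations.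

Key step: step 14

Assumption: superstolide numbering (C1 lactone carbonyl to C27) is kept for all intermediates, and the uncatalysed cycloaddition of step 2 is taken to give both fumarate-face isomers, so that the menthyl esters serve mainly to make them separable.

Step 1
Reactants: 1 fumaryl chloride; 2 (−)-menthol
Product: 3 di-(−)-menthyl fumarate
Conditions: 2 (2.1 equiv), pyridine, CH2Cl2, 0 °C → rt
Reagents that add atoms: (−)-menthol (the second equivalent of 2), C[C@@H]1CC[C@H]([C@@H](C1)O)C(C)C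
Why: Twofold esterification of the diacid chloride by two equivalents of the secondary alcohol (acyl substitution) gives the C2-symmetric chiral fumarate without touching a stereocentre.

Step 2
Reactants: 4 guaiacol; 3 di-(−)-menthyl fumarate
Product: 6 di-(−)-menthyl trans-5,5-dimethoxy-6-oxobicyclo[2.2.2]oct-7-ene-2,3-dicarboxylate (C17 ester syn to the oxo/ketal bridge and C8 ester syn to the C14=C15 bridge), via 6,6-dimethoxycyclohexa-2,4-dien-1-one 5 (not isolated)
Conditions: PhI(OAc)2, MeOH/CH2Cl2, 0 °C → rt, slow addition of 4 to oxidant and excess 3; separation of diastereomers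
Reagents that add atoms: methanol, CO
Why: Oxidative dearomatisation of the phenol in methanol gives the ortho-quinone monoketal 5, which is trapped in a Diels–Alder reaction across its C16 and C9 termini; the ester that must be exo sits on the carbon bonding next to the flat carbonyl (C17) and not next to the ketal, whose methoxy group projects onto the dienophile, so C17-exo/C8-endo is expected, and of the two fumarate-face isomers (diastereomers because of the menthyl groups) the one shown is isolated by crystallisation or chromatography, which fixes C9, C16 and C17 in the absolute sense.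

Step 3
Reactants: 6 Diels–Alder adduct
Product: 8 C18→O11 γ-lactone menthyl C7-ester, via C11 hydroxy diester 7 (not isolated)
Conditions: NaBH4, MeOH/THF, −20 °C; then CSA (cat.), PhMe, 60 °C
Reagents that add atoms: none
Why: Borohydride reduction of the ketone from the open etheno face (the other face is screened by the exo C17 ester) puts O11 beside that ester, and acid-catalysed lactonisation (intramolecular transesterification) then forms the five-membered lactone, which tells the two esters apart and locks H17 against enolisation.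

Step 4
Reactants: 8 lactone ester
Product: 10 C8-methylated lactone ester (methyl syn to C14=C15), via lithium ester enolate 9 (not isolated)
Conditions: LiN(iPr)2, THF/DMPU, −78 °C; then MeI, −78 → −20 °C
Reagents that add atoms: iodomethane, CI
Why: Ester enolate alkylation in which only H8 can be removed, because an enolate at C17 would be a bridgehead (anti-Bredt) double bond of the lactone-bridged bicyclo[3.2.1] subunit, and iodomethane attacks the exocyclic enolate from the etheno side, away from the gem-dimethoxy carbon and the lactone, so the C8 quaternary centre carries methyl syn to C14=C15.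

Step 5
Reactants: 10 methylated lactone ester
Product: 11 C11,C18-diol menthyl C7-ester
Conditions: LiBH4, THF, 0 °C → rt
Reagents that add atoms: none
Why: Chemoselective hydride reduction in which LiBH4 opens the lactone to the diol while the menthyl ester on the quaternary C8 is too hindered to react.

Step 6
Reactants: 11 diol ester
Product: 12 C18 TBS ether (C11 hydroxyl free)
Conditions: TBSCl, imidazole, CH2Cl2/DMF, 0 °C
Reagents that add atoms: tert-butyldimethylsilyl chloride, CC(C)(C)[Si](C)(C)Cl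
Why: Sterically controlled silylation of the primary C18 hydroxyl in the presence of the hindered secondary C11 hydroxyl.

Step 7
Reactants: 12 silyl ether ester
Product: 13 C11,C7-diol
Conditions: LiAlH4, THF, 0 °C → 40 °C
Reagents that add atoms: none
Why: LiAlH4 reduction of the hindered ester to the neopentyl C7 alcohol with release of the second menthol; silyl ether and ketal are inert to hydride.

Step 8
Reactants: 13 diol
Product: 14 C7 TIPS ether (C11 hydroxyl free)
Conditions: TIPSCl, imidazole, DMAP (cat.), DMF, rt → 40 °C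
Reagents that add atoms: triisopropylsilyl chloride, CC(C)[Si](Cl)(C(C)C)C(C)C
Why: Silylation selects the primary (neopentyl) hydroxyl over the secondary one flanked by the ketal carbon and the bridgehead.

Step 9
Reactants: 14 secondary alcohol
Product: 15 C11 ketone with C10 dimethyl ketal
Conditions: Dess–Martin periodinane, NaHCO3, CH2Cl2, rt
Reagents that add atoms: none
Why: Dess–Martin oxidation returns the C11 ketone, which cannot epimerise because neither α-position (ketal carbon, bridgehead) has a removable proton.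

Step 10
Reactants: 15 α,α-dimethoxy ketone
Product: 16 bicyclo[2.2.2]oct-5-en-2-one with C10 methylene
Conditions: SmI2 (excess), THF/MeOH, −78 → 0 °C
Reagents that add atoms: none
Why: Single-electron reduction cleaves each C–OMe bond α to the carbonyl (ketyl, β-elimination, protonation of the resulting enolate, twice), the known reductive demethoxylation of α-alkoxy ketones.

Step 11
Reactants: 17 4-methoxybenzyl alcohol; 18 trichloroethylene
Product: 19 (E)-1,2-dichlorovinyl 4-methoxybenzyl ether
Conditions: KH, THF, 0 °C → rt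
Reagents that add atoms: none
Why: Addition of the potassium alkoxide to dichloroacetylene formed in situ from trichloroethylene (elimination–addition) gives the dichlorovinyl ether, the usual precursor of an alkoxyacetylide.

Step 12
Reactants: 19 dichlorovinyl ether; 16 ketone
Product: 21 C11 (4-methoxybenzyloxy)ethynyl carbinol (alkynyl group syn to C14=C15), via lithium alkoxyacetylide 20 (not isolated)
Conditions: 19, n-BuLi (2 equiv), THF, −78 → −40 °C; then 16, −78 °C
Reagents that add atoms: none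
Why: Dehydrochlorination and chlorine–lithium exchange give acetylide 20, whose 1,2-addition to the ketone comes from the etheno face because the C18 and C7 silyloxymethyl groups shield the other, so the new C11 carbinol carries the two-carbon unit over C14=C15.

Step 13
Reactants: 21 alkynyl carbinol
Product: 22 endo-(E)-2-(4-methoxybenzyloxy)vinyl bicyclo[2.2.2]octenol
Conditions: LiAlH4, THF, 0 °C → rt
Reagents that add atoms: none
Why: Hydroxyl-directed trans-hydroalumination of the propargylic alcohol and protonolysis give the (E)-enol ether, the geometry that the rearrangement translates into C13.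

Step 14
Reactants: 22 alkoxyvinyl bicyclooctenol
Product: 25 cis-decalin C11 ketone with C13 OPMB, via potassium alkoxide 23 (not isolated), via potassium C11 enolate 24 (not isolated)
Conditions: KH, 18-crown-6, THF, 0 °C → rt; then AcOH, −78 °C
Reagents that add atoms: none
Why: Deprotonation by KH, with the crown ether freeing the alkoxide from its counter-ion, weakens the C11–C16 bond so that the 1,5-diene C13=C12–C11–C16–C15=C14 undergoes a concerted [3,3] shift in which C11–C16 breaks, C13–C14 forms, and the C11 enolate and the C15=C16 alkene emerge. The closest known reaction is the anionic oxy-Cope rearrangement of endo-2-vinylbicyclo[2.2.2]oct-5-en-2-ols to cis-fused octalones. Ring A (C9–C10–C11–C12–C13–C14) is closed by the new C13–C14 σ bond within a suprafacial, boat-shaped six-atom pericyclic array, the only one the cage allows because the vinyl group must reach over the etheno bridge. C14 is set by the cage, since C13 can bond only to the face of C14=C15 that looks at the carbinol bridge, which forces the cis ring fusion, and C13 is set by the (E) enol ether, which in the boat turns the OPMB group outward and places O13 cis to C15 on ring A. C8, C9 and C17 pass over unchanged. The step needs diastereoselectivity at C13/C14, secured by cage and alkene geometry, and chemoselectivity against E1cB loss of the C13 alkoxide from the β-alkoxy enolate, secured by the poorly aligned pseudo-equatorial C13–O bond and the cold acetic acid quench.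

Step 15
Reactants: 25 decalin ketone
Product: 26 C11 equatorial alcohol (cis to the C13 ether)
Conditions: NaBH4, MeOH, −40 °C
Reagents that add atoms: none
Why: Borohydride reduction by axial attack on the ring A chair from the convex face, anti to ring B and past the axial H9 and H13, gives the equatorial C11 alcohol required by the target.

Step 16
Reactants: 26 C11 alcohol
Product: 28 C11 methyl ether, via sodium alkoxide 27 (not isolated)
Conditions: NaH, THF/DMF, 0 °C; then MeI, 0 °C → rt
Reagents that add atoms: iodomethane, CI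
Why: Williamson etherification of alkoxide 27 with iodomethane; no other acidic site is present.

Step 17
Reactants: 28 bis-silyl ether
Product: 29 C18 primary alcohol (C7 OTIPS retained)
Conditions: PPTS, MeOH, rt
Reagents that add atoms: none
Why: Acid-catalysed methanolysis cleaves the primary TBS ether far faster than the bulkier neopentyl TIPS ether (steric rate difference in silyl ether solvolysis).

Step 18
Reactants: 29 C18 alcohol
Product: 30 C18 aldehyde
Conditions: Dess–Martin periodinane, NaHCO3, CH2Cl2, 0 °C; used at once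
Reagents that add atoms: none
Why: Dess–Martin oxidation under buffered, base-free conditions gives the β,γ-unsaturated aldehyde without epimerising the allylic C17 centre.

Step 19
Reactants: 30 C18 aldehyde
Product: 31 ethyl (E)-enoate (C18=C19, C20 ester)
Conditions: Ph3P=C(Me)CO2Et, CH2Cl2, rt → 40 °C
Reagents that add atoms: ethyl 2-(triphenylphosphoranylidene)propanoate, CCOC(=O)C(C)=P(c1ccccc1)(c1ccccc1)c1ccccc1
Why: Wittig olefination with the stabilised, essentially non-basic α-methyl ylide gives the (E)-trisubstituted enoate and neither epimerises nor conjugates the aldehyde.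

Step 20
Reactants: 31 enoate
Product: 32 C20 allylic alcohol
Conditions: iBu2AlH, CH2Cl2, −78 °C
Reagents that add atoms: none
Why: 1,2-Reduction of the enoate to the allylic alcohol by iBu2AlH at low temperature.

Step 21
Reactants: 32 allylic alcohol
Product: 33 (E)-enal (C20 aldehyde)
Conditions: MnO2, CH2Cl2, rt
Reagents that add atoms: none
Why: MnO2 oxidises the allylic alcohol selectively to the enal (allylic oxidation) with retention of alkene geometry.

Step 22
Reactants: 34 N-Boc-D-alaninal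
Product: 36 Boc-protected 24,25-anti-25,26-anti homoallylic amino alcohol, via diisopinocampheylborinate 35 (not isolated)
Conditions: (E)-but-2-ene, n-BuLi, KOtBu, THF, −78 → −45 °C; (−)-Ipc2BOMe; BF3·OEt2; 34, −78 °C; then NaOH, H2O2
Reagents that add atoms: (E)-crotylbis(isopinocampheyl)borane of the (+)-α-pinene series, made in the flask from (E)-but-2-ene, C/C=C/CB([C@@H]1C[C@@H]2C[C@H]([C@H]1C)C2(C)C)[C@@H]1C[C@@H]2C[C@H]([C@H]1C)C2(C)C
Why: Asymmetric crotylboration through a closed chair transition state, in which the (E)-crotyl group gives the 24,25-anti pair and the isopinocampheyl groups direct the reagent to the aldehyde face that 1,2-induction from the N-Boc stereocentre also favours (25,26-anti), a matched pairing.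

Step 23
Reactants: 36 Boc amino alcohol
Product: 38 N-acetyl amino alcohol, via ammonium chloride 37 (not isolated)
Conditions: HCl, dioxane, rt; then Ac2O, Et3N, CH2Cl2, 0 °C
Reagents that add atoms: acetic anhydride, CC(=O)OC(C)=O
Why: Acidolysis of the Boc carbamate followed by chemoselective N-acylation of the amine, which is far more nucleophilic than the secondary alcohol.

Step 24
Reactants: 38 N-acetyl amino alcohol
Product: 39 N-acetyl-2,2-dimethyloxazolidine (C25-O/C26-N acetonide) with terminal alkene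
Conditions: 2-methoxypropene, PPTS (cat.), PhMe, 80 °C
Reagents that add atoms: 2-methoxypropene, COC(C)=C
Why: Acid-catalysed N,O-acetal formation with the enol ether gives the cis-4,5-disubstituted oxazolidine, which masks the C25 hydroxyl and the amide N–H that would otherwise close a hemiaminal onto the C23 aldehyde.

Step 25
Reactants: 39 oxazolidine alkene
Product: 41 C23 aldehyde, via ozonide 40 (not isolated)
Conditions: O3, CH2Cl2, −78 °C; then PPh3, −78 °C → rt; used crude
Reagents that add atoms: ozone, [O-][O+]=O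
Why: Ozonolysis with reductive work-up cleaves the terminal alkene to the α-methyl aldehyde, which is used without purification to keep C24 intact.

Step 26
Reactants: 41 C23 aldehyde
Product: 43 22,23-anti-23,24-syn homoallylic alcohol, via diisopinocampheylborinate 42 (not isolated)
Conditions: (E)-but-2-ene, n-BuLi, KOtBu, THF, −78 → −45 °C; (+)-Ipc2BOMe; BF3·OEt2; 41, −78 °C; then NaOH, H2O2
Reagents that add atoms: (E)-crotylbis(isopinocampheyl)borane of the (−)-α-pinene series, made in the flask from (E)-but-2-ene, C/C=C/CB([C@H]1C[C@H]2C[C@@H]([C@@H]1C)C2(C)C)[C@H]1C[C@H]2C[C@@H]([C@@H]1C)C2(C)C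
Why: Second chair-like crotylboration in which the (E)-geometry gives 22,23-anti and the reagent-preferred aldehyde face coincides with the face favoured by 1,2-induction from the α-methyl centre, giving 23,24-syn.

Step 27
Reactants: 43 homoallylic alcohol
Product: 44 C23 TBS ether
Conditions: TBSOTf, 2,6-lutidine, CH2Cl2, −78 → 0 °C
Reagents that add atoms: tert-butyldimethylsilyl triflate, CC(C)(C)[Si](C)(C)OS(=O)(=O)C(F)(F)F
Why: Silylation of the hindered secondary alcohol with the reactive silyl triflate and a hindered base.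

Step 28
Reactants: 44 silyl ether alkene
Product: 47 C21 primary alcohol, via ozonide 45 (not isolated), via C21 aldehyde 46 (not isolated)
Conditions: O3, CH2Cl2/MeOH, −78 °C; then NaBH4, −78 °C → rt
Reagents that add atoms: ozone, [O-][O+]=O
Why: Ozonolysis and in situ borohydride reduction remove the terminal carbon and give the primary alcohol, the α-methyl aldehyde 46 being reduced before it can epimerise.

Step 29
Reactants: 47 C21 alcohol
Product: 48 1-phenyltetrazol-5-yl sulfide
Conditions: 1-phenyl-1H-tetrazole-5-thiol, PPh3, DIAD, THF, 0 °C → rt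
Reagents that add atoms: 1-phenyl-1H-tetrazole-5-thiol, Sc1nnnn1-c1ccccc1
Why: Mitsunobu substitution of the primary alcohol by the acidic heteroaryl thiol.

Step 30
Reactants: 48 sulfide
Product: 49 C21 1-phenyltetrazol-5-yl sulfone
Conditions: (NH4)6Mo7O24·4H2O (cat.), H2O2, EtOH, 0 °C → rt
Reagents that add atoms: hydrogen peroxide, OO
Why: (NH4)6Mo7O24-catalysed peroxide oxidation of the sulfide to the sulfone; silyl ether, N,O-acetal and amide are inert.

Step 31
Reactants: 33 enal; 49 sulfone
Product: 51 (18E,20E)-diene joining decalin and C21–C27 segment, via potassium sulfonyl carbanion 50 (not isolated)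
Conditions: 49, KN(SiMe3)2, THF, −78 °C; then 33, −78 °C → rt
Reagents that add atoms: none
Why: Julia–Kocienski olefination in which the pre-metalated sulfone adds to the aldehyde faster than it deprotonates the γ-position, and Smiles transfer of the tetrazole with loss of SO2 and tetrazolate gives the C20=C21 alkene, for which this sulfone type with a potassium counter-ion in ethereal solvent favours the (E) isomer.

Step 32
Reactants: 51 diene
Product: 52 C7,C23-diol
Conditions: Bu4NF, THF, 0 °C → rt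
Reagents that add atoms: none
Why: Fluoride-induced desilylation removes both the neopentyl TIPS ether and the C23 TBS ether in one operation; PMB ether and N,O-acetal are stable.

Step 33
Reactants: 52 diol
Product: 53 C7 aldehyde (C23 hydroxyl free)
Conditions: TEMPO (cat.), PhI(OAc)2, CH2Cl2, rt
Reagents that add atoms: none
Why: Oxoammonium (TEMPO) oxidation is selective for the primary alcohol over the hindered secondary C23 hydroxyl and gives a non-enolisable aldehyde.

Step 34
Reactants: 53 C7 aldehyde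
Product: 54 (E)-C6 alkenyl pinacolboronate
Conditions: Cl2CHB(pin), CrCl2, LiI, THF, rt
Reagents that add atoms: 2-(dichloromethyl)-4,4,5,5-tetramethyl-1,3,2-dioxaborolane, ClC(Cl)B1OC(C)(C)C(C)(C)O1
Why: Takai–Utimoto olefination with the gem-dimetallated species generated by CrCl2 from the dichloromethylboronate gives the (E)-alkenylboronate; this CrCl2-derived reagent reacts only with the aldehyde and tolerates the free hydroxyl.

Step 35
Reactants: 55 but-2-yn-1-ol
Product: 57 (Z)-3-iodobut-2-en-1-ol, via cyclic alkenylaluminate 56 (not isolated)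
Conditions: NaAlH2(OCH2CH2OMe)2, THF, 0 °C → rt; then I2, −78 °C
Reagents that add atoms: iodine, II
Why: Hydroxyl-directed trans-hydroalumination places aluminium on C3 cis to the carbinol carbon, and iodinolysis with retention gives the (Z)-vinyl iodide.

Step 36
Reactants: 57 (Z)-3-iodobut-2-en-1-ol
Product: 59 methyl (2E,4Z)-5-iodohexa-2,4-dienoate, via (Z)-3-iodobut-2-enal 58 (not isolated)
Conditions: MnO2, Ph3P=CHCO2Me, CH2Cl2, rt
Reagents that add atoms: methyl 2-(triphenylphosphoranylidene)acetate, COC(=O)C=P(c1ccccc1)(c1ccccc1)c1ccccc1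
Why: Tandem allylic oxidation and Wittig olefination in which the sensitive (Z)-iodoenal is trapped as it forms by the stabilised ylide, giving the (2E)-enoate and leaving the (Z)-iodoalkene untouched.

Step 37
Reactants: 54 alkenylboronate; 59 iododienoate
Product: 60 methyl (2E,4Z,6E)-trienoate with free C23 hydroxyl
Conditions: Pd(PPh3)4 (cat.), TlOEt, THF/H2O, rt
Reagents that add atoms: none
Why: Suzuki–Miyaura coupling with retention of both alkene geometries joins C5 to C6 and completes the trienoate; TlOEt speeds up transmetalation so the coupling runs at room temperature.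

Step 38
Reactants: 60 hydroxy trienoate
Product: 61 seco acid
Conditions: LiOH, THF/MeOH/H2O, 0 °C → rt; then 1 M HCl to pH 4
Reagents that add atoms: water (as hydroxide), O
Why: Saponification of the only ester (acyl substitution by hydroxide) gives the hydroxy acid.

Step 39
Reactants: 61 seco acid
Product: 63 16-membered macrolactone (C13 OPMB, C25/C26 acetonide), via mixed anhydride 62 (not isolated)
Conditions: 2,4,6-Cl3C6H2COCl, Et3N, THF, rt; then slow addition to DMAP, PhMe, 40 °C, high dilution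
Reagents that add atoms: none
Why: Yamaguchi macrolactonisation in which the mixed anhydride, through its acylpyridinium ion, is attacked by the only free hydroxyl (C23) under high dilution, closing the 16-membered ring by acyl substitution.

Step 40
Reactants: 63 macrolactone
Product: 64 C13 alcohol
Conditions: DDQ, CH2Cl2/pH 7 buffer, 0 °C
Reagents that add atoms: none
Why: Oxidative cleavage of the PMB ether by DDQ (benzylic hydride abstraction and hydrolysis of the oxocarbenium ion) under buffered conditions at low temperature to spare the diene.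

Step 41
Reactants: 64 C13 alcohol
Product: 66 C13 primary carbamate, via N-trichloroacetyl carbamate 65 (not isolated)
Conditions: Cl3CC(O)NCO, CH2Cl2, 0 °C; then K2CO3, MeOH, 0 °C
Reagents that add atoms: trichloroacetyl isocyanate, O=C=NC(=O)C(Cl)(Cl)Cl
Why: Addition of the only free hydroxyl to the acyl isocyanate and mild methanolysis of the trichloroacetyl group give the primary carbamate (isocyanate carbamoylation).

Step 42
Reactants: 66 carbamate acetonide
Product: 67 superstolide A
Conditions: CSA (cat.), MeOH/H2O, 0 °C → rt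
Reagents that add atoms: none
Why: Acid-catalysed hydrolysis of the N,O-acetal releases the C25 hydroxyl and the acetamide N–H without touching lactone, carbamate, polyenes or any stereocentre.

Compound list
1 | fumaryl chloride | O=C(Cl)/C=C/C(Cl)=O | starting material
2 | (−)-menthol | C[C@@H]1CC[C@H]([C@@H](C1)O)C(C)C | starting material
3 | di-(−)-menthyl fumarate | CC(C)[C@@H]1CC[C@@H](C)C[C@H]1OC(=O)/C=C/C(=O)O[C@@H]1C[C@H](C)CC[C@H]1C(C)C | intermediate
4 | guaiacol | COc1ccccc1O | starting material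
5 | 6,6-dimethoxycyclohexa-2,4-dien-1-one | COC1(OC)C=CC=CC1=O | intermediate (not isolated)
6 | di-(−)-menthyl trans-5,5-dimethoxy-6-oxobicyclo[2.2.2]oct-7-ene-2,3-dicarboxylate, C17 ester syn to oxo bridge, C8 ester syn to etheno bridge | O=C1C(OC)(OC)[C@@H]2C=C[C@H]1[C@H](C(=O)O[C@@H]3C[C@H](C)CC[C@H]3C(C)C)[C@H]2C(=O)O[C@@H]3C[C@H](C)CC[C@H]3C(C)C | intermediate
7 | C11 alcohol of 6, hydroxyl syn to the C8–C17 bridge | O[C@H]1C(OC)(OC)[C@@H]2C=C[C@H]1[C@H](C(=O)O[C@@H]3C[C@H](C)CC[C@H]3C(C)C)[C@H]2C(=O)O[C@@H]3C[C@H](C)CC[C@H]3C(C)C | intermediate (not isolated)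
8 | C18→O11 γ-lactone, menthyl C7 ester, H8 exo | O=C3O[C@H]1C(OC)(OC)[C@@H]2C=C[C@H]1[C@H]3[C@H]2C(=O)O[C@@H]4C[C@H](C)CC[C@H]4C(C)C | intermediate
9 | lithium enolate of 8 at C8 | O=C3O[C@H]1C(OC)(OC)[C@@H]2C=C[C@H]1[C@H]3C2=C([O-])O[C@@H]4C[C@H](C)CC[C@H]4C(C)C.[Li+] | intermediate (not isolated)
10 | C8-methyl lactone ester, methyl syn to C14=C15 | O=C3O[C@H]1C(OC)(OC)[C@@H]2C=C[C@H]1[C@H]3[C@]2(C)C(=O)O[C@@H]4C[C@H](C)CC[C@H]4C(C)C | intermediate
11 | C11,C18-diol, menthyl C7 ester | O[C@H]1C(OC)(OC)[C@@H]2C=C[C@H]1[C@H](CO)[C@]2(C)C(=O)O[C@@H]3C[C@H](C)CC[C@H]3C(C)C | intermediate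
12 | C18 OTBS, C11 OH, menthyl C7 ester | O[C@H]1C(OC)(OC)[C@@H]2C=C[C@H]1[C@H](CO[Si](C)(C)C(C)(C)C)[C@]2(C)C(=O)O[C@@H]3C[C@H](C)CC[C@H]3C(C)C | intermediate
13 | C18 OTBS, C11 OH, C7 OH | O[C@H]1C(OC)(OC)[C@@H]2C=C[C@H]1[C@H](CO[Si](C)(C)C(C)(C)C)[C@]2(C)CO | intermediate
14 | C18 OTBS, C7 OTIPS, C11 OH | O[C@H]1C(OC)(OC)[C@@H]2C=C[C@H]1[C@H](CO[Si](C)(C)C(C)(C)C)[C@]2(C)CO[Si](C(C)C)(C(C)C)C(C)C | intermediate
15 | 3,3-dimethoxybicyclo[2.2.2]oct-5-en-2-one with C18 OTBS, C7 OTIPS, C8 methyl | O=C1C(OC)(OC)[C@@H]2C=C[C@H]1[C@H](CO[Si](C)(C)C(C)(C)C)[C@]2(C)CO[Si](C(C)C)(C(C)C)C(C)C | intermediate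
16 | bicyclo[2.2.2]oct-5-en-2-one with C18 OTBS, C7 OTIPS, C8 methyl | O=C1C[C@@H]2C=C[C@H]1[C@H](CO[Si](C)(C)C(C)(C)C)[C@]2(C)CO[Si](C(C)C)(C(C)C)C(C)C | intermediate
17 | 4-methoxybenzyl alcohol | COc1ccc(CO)cc1 | starting material
18 | trichloroethylene | ClC=C(Cl)Cl | starting material
19 | (E)-1,2-dichlorovinyl 4-methoxybenzyl ether | COc1ccc(CO/C(Cl)=C\Cl)cc1 | intermediate
20 | lithium (4-methoxybenzyloxy)acetylide | [Li]C#COCc1ccc(OC)cc1 | intermediate (not isolated)
21 | C11 (4-methoxybenzyloxy)ethynyl carbinol, alkynyl syn to etheno bridge | O[C@@]1(C#COCc3ccc(OC)cc3)C[C@@H]2C=C[C@H]1[C@H](CO[Si](C)(C)C(C)(C)C)[C@]2(C)CO[Si](C(C)C)(C(C)C)C(C)C | intermediate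
22 | endo-(E)-2-(4-methoxybenzyloxy)vinyl bicyclo[2.2.2]octenol | O[C@@]1(/C=C/OCc3ccc(OC)cc3)C[C@@H]2C=C[C@H]1[C@H](CO[Si](C)(C)C(C)(C)C)[C@]2(C)CO[Si](C(C)C)(C(C)C)C(C)C | intermediate
23 | potassium alkoxide of 22 | [K+].[O-][C@@]1(/C=C/OCc3ccc(OC)cc3)C[C@@H]2C=C[C@H]1[C@H](CO[Si](C)(C)C(C)(C)C)[C@]2(C)CO[Si](C(C)C)(C(C)C)C(C)C | intermediate (not isolated)
24 | potassium C11 enolate of the cis-decalin | [K+].[O-]C1=C[C@H](OCc3ccc(OC)cc3)[C@@H]2C=C[C@H](CO[Si](C)(C)C(C)(C)C)[C@](C)(CO[Si](C(C)C)(C(C)C)C(C)C)[C@@H]2C1 | intermediate (not isolated)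
25 | cis-decalin C11 ketone, C13 OPMB, C18 OTBS, C7 OTIPS | O=C1C[C@H](OCc3ccc(OC)cc3)[C@@H]2C=C[C@H](CO[Si](C)(C)C(C)(C)C)[C@](C)(CO[Si](C(C)C)(C(C)C)C(C)C)[C@@H]2C1 | intermediate
26 | C11 equatorial alcohol, cis to O13 | O[C@@H]1C[C@H](OCc3ccc(OC)cc3)[C@@H]2C=C[C@H](CO[Si](C)(C)C(C)(C)C)[C@](C)(CO[Si](C(C)C)(C(C)C)C(C)C)[C@@H]2C1 | intermediate
27 | sodium alkoxide of 26 | [Na+].[O-][C@@H]1C[C@H](OCc3ccc(OC)cc3)[C@@H]2C=C[C@H](CO[Si](C)(C)C(C)(C)C)[C@](C)(CO[Si](C(C)C)(C(C)C)C(C)C)[C@@H]2C1 | intermediate (not isolated)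
28 | C11 methyl ether | CO[C@@H]1C[C@H](OCc3ccc(OC)cc3)[C@@H]2C=C[C@H](CO[Si](C)(C)C(C)(C)C)[C@](C)(CO[Si](C(C)C)(C(C)C)C(C)C)[C@@H]2C1 | intermediate
29 | C18 alcohol | CO[C@@H]1C[C@H](OCc3ccc(OC)cc3)[C@@H]2C=C[C@H](CO)[C@](C)(CO[Si](C(C)C)(C(C)C)C(C)C)[C@@H]2C1 | intermediate
30 | C18 aldehyde | CO[C@@H]1C[C@H](OCc3ccc(OC)cc3)[C@@H]2C=C[C@H](C=O)[C@](C)(CO[Si](C(C)C)(C(C)C)C(C)C)[C@@H]2C1 | intermediate
31 | ethyl (E)-2-methylpropenoate on C17 (C18=C19, C20 ester) | CO[C@@H]1C[C@H](OCc3ccc(OC)cc3)[C@@H]2C=C[C@H](/C=C(C)/C(=O)OCC)[C@](C)(CO[Si](C(C)C)(C(C)C)C(C)C)[C@@H]2C1 | intermediate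
32 | C20 allylic alcohol | CO[C@@H]1C[C@H](OCc3ccc(OC)cc3)[C@@H]2C=C[C@H](/C=C(C)/CO)[C@](C)(CO[Si](C(C)C)(C(C)C)C(C)C)[C@@H]2C1 | intermediate
33 | C20 (E)-enal | CO[C@@H]1C[C@H](OCc3ccc(OC)cc3)[C@@H]2C=C[C@H](/C=C(C)/C=O)[C@](C)(CO[Si](C(C)C)(C(C)C)C(C)C)[C@@H]2C1 | intermediate
34 | N-Boc-D-alaninal, tert-butyl (R)-(1-oxopropan-2-yl)carbamate | O=C[C@@H](C)NC(=O)OC(C)(C)C | starting material
35 | diisopinocampheylborinate of 36 | C=C[C@H](C)[C@H](OB([C@@H]1C[C@@H]2C[C@H]([C@H]1C)C2(C)C)[C@@H]1C[C@@H]2C[C@H]([C@H]1C)C2(C)C)[C@@H](C)NC(=O)OC(C)(C)C | intermediate (not isolated)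
36 | tert-butyl N-(3-hydroxy-4-methylhex-5-en-2-yl)carbamate, 24,25-anti, 25,26-anti (C26 R) | C=C[C@H](C)[C@H](O)[C@@H](C)NC(=O)OC(C)(C)C | intermediate
37 | ammonium chloride of the amino alcohol | C=C[C@H](C)[C@H](O)[C@@H](C)[NH3+].[Cl-] | intermediate (not isolated)
38 | N-(3-hydroxy-4-methylhex-5-en-2-yl)acetamide, same configuration | C=C[C@H](C)[C@H](O)[C@@H](C)NC(C)=O | intermediate
39 | 3-acetyl-2,2,4-trimethyl-5-(but-3-en-2-yl)oxazolidine, 4,5-cis | C=C[C@H](C)[C@H](O3)[C@@H](C)N(C(C)=O)C3(C)C | intermediate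
40 | ozonide of 39 | C1OOC(O1)[C@H](C)[C@H](O3)[C@@H](C)N(C(C)=O)C3(C)C | intermediate (not isolated)
41 | 2-(3-acetyl-2,2,4-trimethyloxazolidin-5-yl)propanal (C23 aldehyde) | O=C[C@H](C)[C@H](O3)[C@@H](C)N(C(C)=O)C3(C)C | intermediate
42 | diisopinocampheylborinate of 43 | C=C[C@@H](C)[C@H]([C@H](C)[C@H](O3)[C@@H](C)N(C(C)=O)C3(C)C)OB([C@H]1C[C@H]2C[C@@H]([C@@H]1C)C2(C)C)[C@H]1C[C@H]2C[C@@H]([C@@H]1C)C2(C)C | intermediate (not isolated)
43 | C23 homoallylic alcohol, 22,23-anti, 23,24-syn | C=C[C@@H](C)[C@H]([C@H](C)[C@H](O3)[C@@H](C)N(C(C)=O)C3(C)C)O | intermediate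
44 | C23 TBS ether | C=C[C@@H](C)[C@H]([C@H](C)[C@H](O3)[C@@H](C)N(C(C)=O)C3(C)C)O[Si](C)(C)C(C)(C)C | intermediate
45 | ozonide of 44 | C1OOC(O1)[C@@H](C)[C@H]([C@H](C)[C@H](O3)[C@@H](C)N(C(C)=O)C3(C)C)O[Si](C)(C)C(C)(C)C | intermediate (not isolated)
46 | C21 aldehyde | O=C[C@@H](C)[C@H]([C@H](C)[C@H](O3)[C@@H](C)N(C(C)=O)C3(C)C)O[Si](C)(C)C(C)(C)C | intermediate (not isolated)
47 | C21 primary alcohol | OC[C@@H](C)[C@H]([C@H](C)[C@H](O3)[C@@H](C)N(C(C)=O)C3(C)C)O[Si](C)(C)C(C)(C)C | intermediate
48 | C21 1-phenyltetrazol-5-yl sulfide | c1ccc(cc1)-n1nnnc1SC[C@@H](C)[C@H]([C@H](C)[C@H](O3)[C@@H](C)N(C(C)=O)C3(C)C)O[Si](C)(C)C(C)(C)C | intermediate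
49 | C21 1-phenyltetrazol-5-yl sulfone | O=S(=O)(C[C@@H](C)[C@H]([C@H](C)[C@H](O3)[C@@H](C)N(C(C)=O)C3(C)C)O[Si](C)(C)C(C)(C)C)c1nnnn1-c1ccccc1 | intermediate
50 | potassium α-sulfonyl carbanion of 49 | [K+].O=S(=O)([CH-][C@@H](C)[C@H]([C@H](C)[C@H](O3)[C@@H](C)N(C(C)=O)C3(C)C)O[Si](C)(C)C(C)(C)C)c1nnnn1-c1ccccc1 | intermediate (not isolated)
51 | (18E,20E)-diene, C7 OTIPS, C23 OTBS, C13 OPMB, acetonide | CO[C@@H]1C[C@H](OCc5ccc(OC)cc5)[C@@H]2C=C[C@H](/C=C(C)/C=C/[C@@H](C)[C@H]([C@H](C)[C@H](O3)[C@@H](C)N(C(C)=O)C3(C)C)O[Si](C)(C)C(C)(C)C)[C@](C)(CO[Si](C(C)C)(C(C)C)C(C)C)[C@@H]2C1 | intermediate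
52 | C7,C23-diol | CO[C@@H]1C[C@H](OCc5ccc(OC)cc5)[C@@H]2C=C[C@H](/C=C(C)/C=C/[C@@H](C)[C@H]([C@H](C)[C@H](O3)[C@@H](C)N(C(C)=O)C3(C)C)O)[C@](C)(CO)[C@@H]2C1 | intermediate
53 | C7 aldehyde, C23 OH | CO[C@@H]1C[C@H](OCc5ccc(OC)cc5)[C@@H]2C=C[C@H](/C=C(C)/C=C/[C@@H](C)[C@H]([C@H](C)[C@H](O3)[C@@H](C)N(C(C)=O)C3(C)C)O)[C@](C)(C=O)[C@@H]2C1 | intermediate
54 | (E)-C6 alkenyl pinacolboronate, C23 OH | CO[C@@H]1C[C@H](OCc5ccc(OC)cc5)[C@@H]2C=C[C@H](/C=C(C)/C=C/[C@@H](C)[C@H]([C@H](C)[C@H](O3)[C@@H](C)N(C(C)=O)C3(C)C)O)[C@](C)(/C=C/B4OC(C)(C)C(C)(C)O4)[C@@H]2C1 | intermediate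
55 | but-2-yn-1-ol | CC#CCO | starting material
56 | sodium 2,2-bis(2-methoxyethoxy)-3-methyl-1-oxa-2-aluminacyclopent-3-en-2-uide | [Na+].CC1=CCO[Al-]1(OCCOC)OCCOC | intermediate (not isolated)
57 | (Z)-3-iodobut-2-en-1-ol | OC/C=C(C)\I | intermediate
58 | (Z)-3-iodobut-2-enal | O=C/C=C(C)\I | intermediate (not isolated)
59 | methyl (2E,4Z)-5-iodohexa-2,4-dienoate | COC(=O)/C=C/C=C(C)\I | intermediate
60 | methyl (2E,4Z,6E)-trienoate, C23 OH | CO[C@@H]1C[C@H](OCc5ccc(OC)cc5)[C@@H]2C=C[C@H](/C=C(C)/C=C/[C@@H](C)[C@H]([C@H](C)[C@H](O3)[C@@H](C)N(C(C)=O)C3(C)C)O)[C@](C)(/C=C/C(C)=C\C=C\C(=O)OC)[C@@H]2C1 | intermediate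
61 | seco acid | CO[C@@H]1C[C@H](OCc5ccc(OC)cc5)[C@@H]2C=C[C@H](/C=C(C)/C=C/[C@@H](C)[C@H]([C@H](C)[C@H](O3)[C@@H](C)N(C(C)=O)C3(C)C)O)[C@](C)(/C=C/C(C)=C\C=C\C(=O)O)[C@@H]2C1 | intermediate
62 | 2,4,6-trichlorobenzoic mixed anhydride of 61 | CO[C@@H]1C[C@H](OCc5ccc(OC)cc5)[C@@H]2C=C[C@H](/C=C(C)/C=C/[C@@H](C)[C@H]([C@H](C)[C@H](O3)[C@@H](C)N(C(C)=O)C3(C)C)O)[C@](C)(/C=C/C(C)=C\C=C\C(=O)OC(=O)c4c(Cl)cc(Cl)cc4Cl)[C@@H]2C1 | intermediate (not isolated)
63 | macrolactone, C13 OPMB, C25/C26 N-acetyl acetonide | CO[C@@H]1C[C@H](OCc5ccc(OC)cc5)[C@@H]2C=C[C@@H]3/C=C(C)/C=C/[C@@H](C)[C@H]([C@H](C)[C@H](O4)[C@@H](C)N(C(C)=O)C4(C)C)OC(=O)/C=C/C=C(C)\C=C\[C@]3(C)[C@@H]2C1 | intermediate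
64 | macrolactone C13 alcohol | CO[C@@H]1C[C@H](O)[C@@H]2C=C[C@@H]3/C=C(C)/C=C/[C@@H](C)[C@H]([C@H](C)[C@H](O4)[C@@H](C)N(C(C)=O)C4(C)C)OC(=O)/C=C/C=C(C)\C=C\[C@]3(C)[C@@H]2C1 | intermediate
65 | C13 N-trichloroacetyl carbamate | CO[C@@H]1C[C@H](OC(=O)NC(=O)C(Cl)(Cl)Cl)[C@@H]2C=C[C@@H]3/C=C(C)/C=C/[C@@H](C)[C@H]([C@H](C)[C@H](O4)[C@@H](C)N(C(C)=O)C4(C)C)OC(=O)/C=C/C=C(C)\C=C\[C@]3(C)[C@@H]2C1 | intermediate (not isolated)
66 | C13 carbamate, C25/C26 N-acetyl acetonide | CO[C@@H]1C[C@H](OC(N)=O)[C@@H]2C=C[C@@H]3/C=C(C)/C=C/[C@@H](C)[C@H]([C@H](C)[C@H](O4)[C@@H](C)N(C(C)=O)C4(C)C)OC(=O)/C=C/C=C(C)\C=C\[C@]3(C)[C@@H]2C1 | intermediate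
67 | superstolide A | CO[C@@H]1C[C@H](OC(N)=O)[C@@H]2C=C[C@@H]3/C=C(C)/C=C/[C@@H](C)[C@H]([C@H](C)[C@H](O)[C@@H](C)NC(C)=O)OC(=O)/C=C/C=C(C)\C=C\[C@]3(C)[C@@H]2C1 | target

Total step count: 42.
Longest linear sequence: 30 steps (steps 1–10, 12–21, 31–34, 37–42, from fumaryl chloride and menthol to the target).

Steps most likely to fail

Step 2. The transient dienone 5 may dimerise faster than it adds the hindered fumarate, and the two face isomers may resist separation. The fallback sets out from fumarate 3 and uses commercial 4-bromo-2-methoxyphenol in place of 4. Oxidation with PhI(OAc)2 in methanol gives 4-bromo-6,6-dimethoxycyclohexa-2,4-dien-1-one F1, in which the bromine retards self-dimerisation, so it can be heated with 3 in toluene without methanol or a large excess of dienophile. This gives the 14-bromo adduct F2 in the same orientation, and its diastereomers are separated by crystallisation. Radical reduction of the vinyl bromide (Bu3SnH, AIBN, PhH, 80 °C) returns to 6.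

Step 14. The C13 alkoxide may be lost from enolate 24 by β-elimination, or alkoxide 23 may fragment, before rearrangement and quench are complete. The fallback sets out from carbinol 22, which is silylated (1-(trimethylsilyl)imidazole, CH2Cl2) to the trimethylsilyl ether F3. Heating F3 (PhMe, sealed tube, about 200 °C) effects the neutral siloxy-Cope rearrangement through the same boat and gives the trimethylsilyl enol ether F4 directly, with no free enolate. Buffered methanolysis of F4 (citric acid, MeOH, 0 °C) arrives at ketone 25.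

Step 39. Acylation of the hindered C23 hydroxyl may be slow enough for oligomerisation and DMAP-induced isomerisation of the 2E,4Z unit to compete. The fallback forms the ester bond intermolecularly and closes the ring by C–C coupling, setting out from boronate 54 and ester 59. Ester 59 is saponified (LiOH, THF/H2O) to (2E,4Z)-5-iodohexa-2,4-dienoic acid F5. The C23 hydroxyl of 54 is acylated with F5 (2,4,6-Cl3C6H2COCl, Et3N, DMAP, PhMe) to the C23 iododienoate ester F6. Intramolecular Suzuki–Miyaura coupling of F6 (Pd(PPh3)4, TlOEt, THF/H2O, high dilution) forms C5–C6 and arrives at macrolactone 63.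

Further compounds
F1 | step 2 | 4-bromo-6,6-dimethoxycyclohexa-2,4-dien-1-one | COC1(OC)C=C(Br)C=CC1=O
F2 | step 2 | 14-bromo analogue of adduct 6 (bromine on the etheno carbon next to C9) | O=C1C(OC)(OC)[C@@H]2C(Br)=C[C@H]1[C@H](C(=O)O[C@@H]3C[C@H](C)CC[C@H]3C(C)C)[C@H]2C(=O)O[C@@H]3C[C@H](C)CC[C@H]3C(C)C
F3 | step 14 | trimethylsilyl ether of carbinol 22 | C[Si](C)(C)O[C@@]1(/C=C/OCc3ccc(OC)cc3)C[C@@H]2C=C[C@H]1[C@H](CO[Si](C)(C)C(C)(C)C)[C@]2(C)CO[Si](C(C)C)(C(C)C)C(C)C
F4 | step 14 | C11 trimethylsilyl enol ether of decalin ketone 25 | C[Si](C)(C)OC1=C[C@H](OCc3ccc(OC)cc3)[C@@H]2C=C[C@H](CO[Si](C)(C)C(C)(C)C)[C@](C)(CO[Si](C(C)C)(C(C)C)C(C)C)[C@@H]2C1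
F5 | step 39 | (2E,4Z)-5-iodohexa-2,4-dienoic acid | OC(=O)/C=C/C=C(C)\I
F6 | step 39 | C23 (2E,4Z)-5-iodohexa-2,4-dienoate of boronate 54 | CO[C@@H]1C[C@H](OCc5ccc(OC)cc5)[C@@H]2C=C[C@H](/C=C(C)/C=C/[C@@H](C)[C@H]([C@H](C)[C@H](O3)[C@@H](C)N(C(C)=O)C3(C)C)OC(=O)/C=C/C=C(C)\I)[C@](C)(/C=C/B4OC(C)(C)C(C)(C)O4)[C@@H]2C1
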